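(The numbers in the tables are calculated with constants of no real substance.)

The chair opened by asking what the flask will give and had the charges and readings read out.

the same everywhere: free catalyst 0.12 mol%

| flask | left-handed substrate | right-handed substrate | solid reagent | remark | time |
|---|---|---|---|---|---|
| alder | 10 mM | 10 mM | 1.1 equiv | run made earlier |  |
| flask | 20 mM | 20 mM | 1.10 equiv |  | 80 min |

- alder (time / min: left-handed substrate / %, right-handed substrate / %): 0.667: 49.3, 50.5; 1.33: 49.0, 49.6; 3.00: 49.7, 50.4; 8.00: 46.2, 49.6

(standard deviation of a reading: 0.5 percentage points)

- free catalyst is single-handed; left-handed substrate and right-handed substrate are mirror images of each other, charged as a racemate, each of them at the stated concentration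
- given per volume of solution although it is solid: solid reagent
- the numbers in the tables scatter with a standard deviation of 0.5 percentage points
- at the start none of the solid reagent is in solution
- an excess is below zero if the other one leads
- no earlier run changes the charge of free catalyst; that part of a forecast is a guess

- part of the left-handed substrate and right-handed substrate charged together that has reacted at 80 min
- excess of left-handed product over right-handed product in the product at 80 min
- excess of right-handed substrate over left-handed substrate among what is left of the two at 80 min

The kineticist proposed counting turnovers. The flask starts with c(free catalyst) = 0.0240 mM against 40.0 mM of the two substrates together, so the full count, meaning the rounds each catalyst charged must make on average to convert the entire charge, is 1670. Conversion is therefore rounds (the turnover number) divided by the full count. The alder run has the same loading and so the same full count.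

The secretary then read that run. The readings stand flat to 3.00 min, and by 8.00 min conversion is 4.20%, or 70.0 rounds. This is rough, since each reading scatters by 0.5 percentage points, but it suggests about 14.0 min⁻¹ once the reaction is moving.

The forecaster, doubling the alder rate constant for twice the catalyst concentration, gave c 45%, eP 82% and eS 66%, and added “Catalyst order, dissolution and selectivity remain uncertain”.

The kineticist's own reckoning was that this c asks for 750 rounds, fewer than the full count but ten times the alder count. At the alder pace that takes 53.6 min. The alder readings stop at 8.00 min, earlier than that, so how long a catalyst lasts stays open.

The flask gives c 31.1%, eP 77.1% and eS 21.7%.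

    free catalyst + left-handed substrate ⇌ catalyst intermediate A (K = 110 M⁻¹, k = 25000 M⁻¹ s⁻¹)
    free catalyst + right-handed substrate ⇌ catalyst intermediate B (K = 30.0 M⁻¹, k = 1600 M⁻¹ s⁻¹)
    partner + catalyst intermediate A → free catalyst + left-handed product (k = 50.0 M⁻¹ s⁻¹)
    partner + catalyst intermediate B → free catalyst + right-handed product (k = 18.0 M⁻¹ s⁻¹)
    left-handed substrate ⇌ right-handed substrate (k = 7.10 × 10⁻⁵ s⁻¹)
    solid reagent ⇌ partner, rate k6*(cs6 - [partner]) while solid is left; crystals form when [partner] > cs6 (solubility = 13.0 mM, k = 0.00460 s⁻¹)
    partner + free catalyst → spent catalyst (k = 0.160 M⁻¹ s⁻¹)

So each catalyst charged made on average 519 rounds, fewer than the 750 that the forecast's c asks, and by 80.0 min the spent catalyst stands at 93.8% of the catalyst charged. The left-handed lead among those rounds comes from the return of catalyst intermediate B to free catalyst + right-handed substrate: the run without that step gives eP −89.6% instead of 77.1%, so this return is the main reason. In the neighbour flask with 0.03 mol% of free catalyst, the full count is 6670, so 519 rounds, carried over unchanged, reckon to c 7.79%. The computed c there is 9.69%.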